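**Strategy**

Everything rests on cutting the aryl ether bond O1–C8a of the chromene together with the C8–carbonyl bond. Ring B carries three contiguous functions, the C7 oxygen, the C8 acyl group and the C8a–O1 ether, next to the cis C3=C4 alkene: the signature of a 3-alkoxyaryne (C8≡C8a) captured by a tethered alkoxide. In one operation the tertiary alkoxide of an open-chain (Z)-allylic alcohol adds to the aryne, which closes the pyran ring, and the C8 aryllithium so formed is intercepted by the ring A aldehyde. The precursor is a simple 3-fluoroaryl MOM ether with neither the pyran ring nor the diaryl carbon bridge.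

Key step: step 9

Remark: ring B is numbered as a 2H-chromene (O1, C2 to C8a) and ring A is the pentasubstituted benzaldehyde ring. The target has no stereocentre; the carbinol centre of 18 is formed racemic and is removed in step 10.

**Route**

Step 1
Reactants: 1 4-bromo-3-fluorophenol
Product: 2 1-bromo-2-fluoro-4-(methoxymethoxy)benzene
Conditions: MOMCl, iPr2NEt, CH2Cl2, 0 °C → rt
Reagents that add atoms: chloromethyl methyl ether (MOMCl) COCCl
Why: Williamson-type O-alkylation of the phenol with the reactive α-chloro ether installs the MOM acetal that later directs metalation and stabilises the C8 anion.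

Step 2
Reactants: 2 1-bromo-2-fluoro-4-(methoxymethoxy)benzene; 3 2-methylbut-3-yn-2-ol
Product: 4 4-[2-fluoro-4-(methoxymethoxy)phenyl]-2-methylbut-3-yn-2-ol
Conditions: PdCl2(PPh3)2 (cat.), CuI (cat.), Et3N, 70 °C
Reagents that add atoms: none
Why: Sonogashira coupling (oxidative addition of the aryl bromide to zerovalent palladium, then transmetalation of the copper acetylide) is routine for such bromides, and the aryl fluoride and MOM ether are inert.

Step 3
Reactants: 4 4-[2-fluoro-4-(methoxymethoxy)phenyl]-2-methylbut-3-yn-2-ol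
Product: 5 (Z)-4-[2-fluoro-4-(methoxymethoxy)phenyl]-2-methylbut-3-en-2-ol
Conditions: H2 (1 atm), Pd/CaCO3 poisoned with Pb(OAc)2, quinoline, EtOAc, rt
Reagents that add atoms: none
Why: Lindlar semihydrogenation delivers both hydrogens syn from the catalyst surface, which sets the Z alkene that holds the carbinol oxygen next to the ring; quinoline suppresses over-reduction.

Step 4
Reactants: 6 2-hydroxy-3-methylbenzaldehyde
Product: 8 2,5-dihydroxy-3-methylbenzaldehyde, via potassium aryl sulfate 7 (not isolated)
Conditions: K2S2O8, aq. KOH, 15 °C → rt; then aq. HCl, 80 °C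
Reagents that add atoms: potassium persulfate [K+].[K+].[O-]S(=O)(=O)OOS(=O)(=O)[O-]
Why: Elbs persulfate oxidation: the phenoxide attacks peroxydisulfate through its free para position and acid hydrolyses the aryl sulfate, the method that converts salicylaldehyde into gentisaldehyde; a modest conversion is acceptable at this first step.

Step 5
Reactants: 8 2,5-dihydroxy-3-methylbenzaldehyde
Product: 9 2-hydroxy-5-(methoxymethoxy)-3-methylbenzaldehyde
Conditions: MOMCl (1.05 equiv), iPr2NEt, CH2Cl2, 0 °C
Reagents that add atoms: chloromethyl methyl ether (MOMCl) COCCl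
Why: The 2-OH is tied up in a hydrogen bond to the aldehyde and flanked by the methyl group, so selective Williamson-type etherification with one equivalent of MOMCl should occur at the free 5-OH.

Step 6
Reactants: 9 2-hydroxy-5-(methoxymethoxy)-3-methylbenzaldehyde; 10 1-bromo-3-methylbut-2-ene (prenyl bromide)
Product: 11 5-(methoxymethoxy)-3-methyl-2-[(3-methylbut-2-en-1-yl)oxy]benzaldehyde
Conditions: K2CO3, DMF, rt → 40 °C
Reagents that add atoms: none
Why: Williamson etherification of the remaining chelated phenol with the allylic bromide; O-alkylation dominates in DMF and the temperature is far below that of a Claisen rearrangement.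

Step 7
Reactants: 11 5-(methoxymethoxy)-3-methyl-2-[(3-methylbut-2-en-1-yl)oxy]benzaldehyde
Product: 12 1-(dimethoxymethyl)-5-(methoxymethoxy)-3-methyl-2-[(3-methylbut-2-en-1-yl)oxy]benzene
Conditions: HC(OMe)3, MeOH, PPTS (cat.), rt; Et3N quench
Reagents that add atoms: methanol CO; trimethyl orthoformate COC(OC)OC
Why: Acid-catalysed acetalisation driven by the orthoformate as water scavenger masks the aldehyde and turns it into a directing group; PPTS is mild enough to leave the aryl MOM and prenyl ethers intact.

Step 8
Reactants: 12 1-(dimethoxymethyl)-5-(methoxymethoxy)-3-methyl-2-[(3-methylbut-2-en-1-yl)oxy]benzene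
Product: 14 2-(dimethoxymethyl)-6-(methoxymethoxy)-4-methyl-3-[(3-methylbut-2-en-1-yl)oxy]benzaldehyde, via aryllithium 13 (not isolated)
Conditions: n-BuLi (1.15 equiv), THF, −40 → 0 °C; DMF, −78 °C → rt; H2O
Reagents that add atoms: N,N-dimethylformamide CN(C)C=O
Why: Directed ortho-metalation removes the only ring proton flanked by two coordinating groups (acetal and OMOM), and the aryllithium is formylated by DMF (Bouveault-type formylation).

Step 9
Reactants: 5 (Z)-4-[2-fluoro-4-(methoxymethoxy)phenyl]-2-methylbut-3-en-2-ol; 14 2-(dimethoxymethyl)-6-(methoxymethoxy)-4-methyl-3-[(3-methylbut-2-en-1-yl)oxy]benzaldehyde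
Product: 18 [2-(dimethoxymethyl)-6-(methoxymethoxy)-4-methyl-3-(3-methylbut-2-enyloxy)phenyl][7-(methoxymethoxy)-2,2-dimethyl-2H-chromen-8-yl]methanol (racemic), via fluoroaryllithium 15 (not isolated), via aryne 16 (not isolated), via 8-lithiochromene 17 (not isolated)
Conditions: lithium 2,2,6,6-tetramethylpiperidide (LiTMP, 2.3 equiv), THF (0.02 M), −78 °C, then → −10 °C; re-cool to −78 °C, add 14, → 0 °C; H2O
Reagents that add atoms: none
Why: LiTMP forms the lithium alkoxide and then removes the arene proton flanked by F and OMOM to give 15, which on warming loses LiF to give 3-alkoxyaryne 16; the tethered tertiary alkoxide adds to the aryne carbon that carried fluorine, forming O1–C8a and the pyran ring and leaving the charge at C8 as aryllithium 17, which adds to aldehyde 14. The closest known reaction types are the intramolecular alkoxide–aryne ring closure (Bunnett-type benzyne cyclisation) and tandem aryne addition–electrophile trapping; 17 is the species otherwise reached by lithiating a 7-alkoxy-2,2-dimethylchromene between its two oxygens. The six-membered ring closes in a formally 6-exo-dig mode, with the aryne bond exocyclic to the new ring. Regiochemistry is doubly secured: attack at the other aryne carbon would need an impossible meta-bridged ring, and the inductively withdrawing 3-OMOM group also directs nucleophiles to the distal aryne carbon and then chelates the C8 lithium. The step needs intramolecular O-attack to outrun intermolecular addition of aryllithium or amide to the aryne; the Z alkene (which holds the alkoxide over C8a), high dilution and the hindered, poorly nucleophilic amide base should secure this. The new carbinol stereocentre is formed without control and is erased in step 10.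

Step 10
Reactants: 18 [2-(dimethoxymethyl)-6-(methoxymethoxy)-4-methyl-3-(3-methylbut-2-enyloxy)phenyl][7-(methoxymethoxy)-2,2-dimethyl-2H-chromen-8-yl]methanol
Product: 19 [2-(dimethoxymethyl)-6-(methoxymethoxy)-4-methyl-3-(3-methylbut-2-enyloxy)phenyl][7-(methoxymethoxy)-2,2-dimethyl-2H-chromen-8-yl]methanone
Conditions: Dess–Martin periodinane, NaHCO3, CH2Cl2, 0 °C → rt
Reagents that add atoms: none
Why: Dess–Martin oxidation of the doubly benzylic secondary alcohol to the diaryl ketone under buffered conditions should spare the acetal, the MOM ethers and both alkenes, and it removes the stereocentre.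

Step 11
Reactants: 19 [2-(dimethoxymethyl)-6-(methoxymethoxy)-4-methyl-3-(3-methylbut-2-enyloxy)phenyl][7-(methoxymethoxy)-2,2-dimethyl-2H-chromen-8-yl]methanone
Product: 20 3-hydroxy-2-(7-hydroxy-2,2-dimethyl-2H-chromene-8-carbonyl)-5-methyl-6-[(3-methylbut-2-en-1-yl)oxy]benzaldehyde (target)
Conditions: 1 M aq. HCl, THF, 0 °C → rt
Reagents that add atoms: water O
Why: Acid hydrolysis should cleave the dimethyl acetal and the two MOM ethers, both of which sit ortho to the ketone and are cleaved with carbonyl assistance, under acid mild enough to leave the prenyl aryl ether and the chromene untouched.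

**Compound list**

1 | 4-bromo-3-fluorophenol | Oc1ccc(Br)c(F)c1 | starting material
2 | 1-bromo-2-fluoro-4-(methoxymethoxy)benzene | COCOc1ccc(Br)c(F)c1 | intermediate
3 | 2-methylbut-3-yn-2-ol | CC(C)(O)C#C | starting material
4 | 4-[2-fluoro-4-(methoxymethoxy)phenyl]-2-methylbut-3-yn-2-ol | COCOc1ccc(C#CC(C)(C)O)c(F)c1 | intermediate
5 | (Z)-4-[2-fluoro-4-(methoxymethoxy)phenyl]-2-methylbut-3-en-2-ol | COCOc1ccc(/C=C\C(C)(C)O)c(F)c1 | intermediate
6 | 2-hydroxy-3-methylbenzaldehyde | Cc1cccc(C=O)c1O | starting material
7 | potassium 3-formyl-4-hydroxy-5-methylphenyl sulfate | Cc1cc(OS(=O)(=O)[O-])cc(C=O)c1O.[K+] | intermediate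
8 | 2,5-dihydroxy-3-methylbenzaldehyde | Cc1cc(O)cc(C=O)c1O | intermediate
9 | 2-hydroxy-5-(methoxymethoxy)-3-methylbenzaldehyde | COCOc1cc(C)c(O)c(C=O)c1 | intermediate
10 | 1-bromo-3-methylbut-2-ene (prenyl bromide) | CC(C)=CCBr | starting material
11 | 5-(methoxymethoxy)-3-methyl-2-[(3-methylbut-2-en-1-yl)oxy]benzaldehyde | COCOc1cc(C)c(OCC=C(C)C)c(C=O)c1 | intermediate
12 | 1-(dimethoxymethyl)-5-(methoxymethoxy)-3-methyl-2-[(3-methylbut-2-en-1-yl)oxy]benzene | COCOc1cc(C)c(OCC=C(C)C)c(C(OC)OC)c1 | intermediate
13 | [2-(dimethoxymethyl)-6-(methoxymethoxy)-4-methyl-3-(3-methylbut-2-enyloxy)phenyl]lithium | COCOc1cc(C)c(OCC=C(C)C)c(C(OC)OC)c1[Li] | intermediate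
14 | 2-(dimethoxymethyl)-6-(methoxymethoxy)-4-methyl-3-[(3-methylbut-2-en-1-yl)oxy]benzaldehyde | COCOc1cc(C)c(OCC=C(C)C)c(C(OC)OC)c1C=O | intermediate
15 | lithium (Z)-4-[2-fluoro-3-lithio-4-(methoxymethoxy)phenyl]-2-methylbut-3-en-2-olate | COCOc1ccc(/C=C\C(C)(C)O[Li])c(F)c1[Li] | intermediate
16 | lithium (Z)-4-[4-(methoxymethoxy)-2,3-didehydrophenyl]-2-methylbut-3-en-2-olate (aryne) | COCOC1=CC=C(/C=C\C(C)(C)O[Li])C#C1 | intermediate
17 | [7-(methoxymethoxy)-2,2-dimethyl-2H-chromen-8-yl]lithium | COCOc1ccc2C=CC(C)(C)Oc2c1[Li] | intermediate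
18 | [2-(dimethoxymethyl)-6-(methoxymethoxy)-4-methyl-3-(3-methylbut-2-enyloxy)phenyl][7-(methoxymethoxy)-2,2-dimethyl-2H-chromen-8-yl]methanol (racemic) | COCOc1ccc2C=CC(C)(C)Oc2c1C(O)c1c(OCOC)cc(C)c(OCC=C(C)C)c1C(OC)OC | intermediate
19 | [2-(dimethoxymethyl)-6-(methoxymethoxy)-4-methyl-3-(3-methylbut-2-enyloxy)phenyl][7-(methoxymethoxy)-2,2-dimethyl-2H-chromen-8-yl]methanone | COCOc1ccc2C=CC(C)(C)Oc2c1C(=O)c1c(OCOC)cc(C)c(OCC=C(C)C)c1C(OC)OC | intermediate
20 | 3-hydroxy-2-(7-hydroxy-2,2-dimethyl-2H-chromene-8-carbonyl)-5-methyl-6-[(3-methylbut-2-en-1-yl)oxy]benzaldehyde | CC(C)=CCOc1c(C)cc(O)c(C(=O)c2c(O)ccc3c2OC(C)(C)C=C3)c1C=O | target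

**Step count and risks**

Total step count: 11. Longest linear sequence: 8 steps (steps 4 to 11, from 2-hydroxy-3-methylbenzaldehyde).

Steps most likely to fail:

1. Step 9. The aryne may be consumed intermolecularly (addition of a second aryllithium or of the amide base, oligomerisation) faster than the tethered alkoxide can close the ring, or aryllithium 17 may be protonated before the aldehyde arrives. Fallback, setting out from 5 (with 14) and returning at 19: 5 would be lithiated with LiTMP and kept at −78 °C so that fluoroaryllithium 15 does not lose LiF and is trapped directly by 14. This should give [2-(dimethoxymethyl)-6-(methoxymethoxy)-4-methyl-3-(3-methylbut-2-enyloxy)phenyl]{2-fluoro-3-[(Z)-3-hydroxy-3-methylbut-1-enyl]-6-(methoxymethoxy)phenyl}methanol F1. Dess–Martin oxidation of the secondary carbinol should give the 2-fluorobenzophenone [2-(dimethoxymethyl)-6-(methoxymethoxy)-4-methyl-3-(3-methylbut-2-enyloxy)phenyl]{2-fluoro-3-[(Z)-3-hydroxy-3-methylbut-1-enyl]-6-(methoxymethoxy)phenyl}methanone F2. NaH in THF/DMF should then close the pyran ring by intramolecular SNAr of the tertiary alkoxide at the C–F carbon activated by the ortho ketone, giving 19; the MOM group on the ring A phenol blocks the competing xanthone closure.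

2. Step 8. The butyllithium may deprotonate next to the allylic ether oxygen of the prenyl group (followed by Wittig rearrangement or loss of the prenyl group) in competition with ring metalation. Fallback, setting out from 9 and returning at 14: the chelated phenol of 9 would be silylated (TIPSOTf, 2,6-lutidine, CH2Cl2) to give 5-(methoxymethoxy)-3-methyl-2-(triisopropylsilyloxy)benzaldehyde F3. Acetalisation as in step 7 should give [2-(dimethoxymethyl)-4-(methoxymethoxy)-6-methylphenoxy]triisopropylsilane F4. n-BuLi then DMF as in step 8, now with no allylic ether in the molecule, should give 2-(dimethoxymethyl)-6-(methoxymethoxy)-4-methyl-3-(triisopropylsilyloxy)benzaldehyde F5. CsF and prenyl bromide 10 in DMF would then remove the silyl group and alkylate the liberated phenoxide in the same flask, giving 14.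

3. Step 11. Acid may ionise the prenyl aryl ether (loss of the prenyl group) or attack the chromene before both MOM ethers are cleaved. Fallback, setting out from 19 and returning at 20: the unmasking would be staged so that the MOM ethers are removed without protic acid. PPTS in wet acetone at rt should hydrolyse only the dimethyl acetal and give 3-(methoxymethoxy)-2-[7-(methoxymethoxy)-2,2-dimethyl-2H-chromene-8-carbonyl]-5-methyl-6-(3-methylbut-2-enyloxy)benzaldehyde F6. TMSOTf with 2,2'-bipyridyl in CH2Cl2 at 0 °C, followed by water, should then excise the two aryl MOM groups through pyridinium intermediates under non-acidic conditions and give 20.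

**Further compounds**

F1 | step 9 | [2-(dimethoxymethyl)-6-(methoxymethoxy)-4-methyl-3-(3-methylbut-2-enyloxy)phenyl]{2-fluoro-3-[(Z)-3-hydroxy-3-methylbut-1-enyl]-6-(methoxymethoxy)phenyl}methanol | COCOc1ccc(/C=C\C(C)(C)O)c(F)c1C(O)c1c(OCOC)cc(C)c(OCC=C(C)C)c1C(OC)OC
F2 | step 9 | [2-(dimethoxymethyl)-6-(methoxymethoxy)-4-methyl-3-(3-methylbut-2-enyloxy)phenyl]{2-fluoro-3-[(Z)-3-hydroxy-3-methylbut-1-enyl]-6-(methoxymethoxy)phenyl}methanone | COCOc1ccc(/C=C\C(C)(C)O)c(F)c1C(=O)c1c(OCOC)cc(C)c(OCC=C(C)C)c1C(OC)OC
F3 | step 8 | 5-(methoxymethoxy)-3-methyl-2-(triisopropylsilyloxy)benzaldehyde | COCOc1cc(C)c(O[Si](C(C)C)(C(C)C)C(C)C)c(C=O)c1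
F4 | step 8 | [2-(dimethoxymethyl)-4-(methoxymethoxy)-6-methylphenoxy]triisopropylsilane | COCOc1cc(C)c(O[Si](C(C)C)(C(C)C)C(C)C)c(C(OC)OC)c1
F5 | step 8 | 2-(dimethoxymethyl)-6-(methoxymethoxy)-4-methyl-3-(triisopropylsilyloxy)benzaldehyde | COCOc1cc(C)c(O[Si](C(C)C)(C(C)C)C(C)C)c(C(OC)OC)c1C=O
F6 | step 11 | 3-(methoxymethoxy)-2-[7-(methoxymethoxy)-2,2-dimethyl-2H-chromene-8-carbonyl]-5-methyl-6-(3-methylbut-2-enyloxy)benzaldehyde | COCOc1ccc2C=CC(C)(C)Oc2c1C(=O)c1c(OCOC)cc(C)c(OCC=C(C)C)c1C=O
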